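The cyclohexene ring (C1 carries the ketone carbon C7, C2 the prenyl group, C3 the methyl group, C3=C4, C5 is CH2, C6 carries phenyl) contains the γ,δ-unsaturated carbonyl array C7–C1–C2–C3=C4. Disconnecting C1–C2 and tying C4 to C7 through oxygen leads to a trans-4-phenyl-6-alkenyl δ-lactone whose ring already spans C5 and C6. The Ireland–Claisen ring contraction of its silyl ketene acetal closes the carbocycle, forms C1–C2, places the C3=C4 alkene and sets C1 and C2 in one operation, transferring the carbinol configuration and the E-alkene geometry. The all-cis acid is then aroylated, epimerised at C1 and deprotected.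

Key step: step 6

Remark: the ring numbering above is used throughout and reagents without a number are assumed commercial. Re-derivation of the boat transition state confirms that the (4S,6R)-trans lactone with the E alkene should give the (1R,2S,6S) all-cis acid, so the precursor structure needs no correction.

Step 1
Reactants: 1 4-methylpent-3-en-1-ol
Product: 3 (2E)-2,6-dimethylhepta-2,5-dienal, via 4-methylpent-3-enal 2 (not isolated)
Conditions: DMP, NaHCO3, CH2Cl2, 0 °C; aq. Na2S2O3/NaHCO3 wash; dried solution, then Ph3P=C(CH3)CHO, CH2Cl2, 40 °C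
Reagents that add atoms: 2-(triphenylphosphoranylidene)propanal, CC(C=O)=P(c1ccccc1)(c1ccccc1)c1ccccc1
Why: Buffered Dess–Martin oxidation should give the β,γ-unsaturated aldehyde without alkene migration, and the Wittig reaction of the formyl-stabilised ylide is E-selective, so the new CH2 ends trans to CHO.

Step 2
Reactants: 3 (2E)-2,6-dimethylhepta-2,5-dienal
Product: 5 (4R,5E)-5,9-dimethyldeca-1,5,8-trien-4-ol, via diisopinocampheylborinate 4 (not isolated)
Conditions: (+)-Ipc2BOMe [(−)-α-pinene series], allylMgBr, Et2O, 0 °C to rt; then 3, −78 °C; then NaOH, H2O2, 0 °C to rt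
Reagents that add atoms: allylmagnesium bromide, C=CC[Mg]Br
Why: Brown allylboration through a closed chair transition state, in which the allylborane of the (−)-α-pinene series delivers allyl to the Re face of the α-methyl enal and so sets the carbinol centre as R.

Step 3
Reactants: 5 (4R,5E)-5,9-dimethyldeca-1,5,8-trien-4-ol; 6 acryloyl chloride
Product: 7 (4R,5E)-5,9-dimethyldeca-1,5,8-trien-4-yl prop-2-enoate
Conditions: Et3N, DMAP (cat.), CH2Cl2, −20 to 0 °C
Reagents that add atoms: acryloyl chloride (6), C=CC(Cl)=O
Why: DMAP-catalysed O-acylation of the secondary allylic alcohol by the acid chloride touches no bond at the stereocentre.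

Step 4
Reactants: 7 (4R,5E)-5,9-dimethyldeca-1,5,8-trien-4-yl prop-2-enoate
Product: 8 (6R)-6-[(2E)-6-methylhepta-2,5-dien-2-yl]-5,6-dihydro-2H-pyran-2-one
Conditions: Grubbs II (5 mol%), CH2Cl2 (0.005 M), 40 °C
Reagents that add atoms: none
Why: Ring-closing metathesis, in which the catalyst loads on the monosubstituted allyl alkene and closes the six-membered ring onto the acrylate with loss of ethene, the trisubstituted alkenes being much slower partners at high dilution.

Step 5
Reactants: 8 (6R)-6-[(2E)-6-methylhepta-2,5-dien-2-yl]-5,6-dihydro-2H-pyran-2-one; 9 phenylboronic acid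
Product: 10 (4S,6R)-6-[(2E)-6-methylhepta-2,5-dien-2-yl]-4-phenyltetrahydro-2H-pyran-2-one (trans lactone)
Conditions: [Rh(OH)(cod)]2 (2.5 mol%), dioxane/H2O 10:1, 40 °C
Reagents that add atoms: phenylboronic acid (9), OB(O)c1ccccc1
Why: Hayashi–Miyaura rhodium-catalysed conjugate addition, in which the phenyl–rhodium species should add to the enoate face opposite the pseudo-equatorial alkenyl group of the half-chair lactone and so set the phenyl-bearing centre (future C6) trans to the carbinol centre, the isolated alkenes being inert.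

Step 6
Reactants: 10 (4S,6R)-6-[(2E)-6-methylhepta-2,5-dien-2-yl]-4-phenyltetrahydro-2H-pyran-2-one
Product: 13 (1R,2S,6S)-3-methyl-2-(3-methylbut-2-en-1-yl)-6-phenylcyclohex-3-ene-1-carboxylic acid, via TBS ketene acetal 11 (not isolated), via TBS ester 12 (not isolated)
Conditions: LDA, TBSCl, DMPU, THF, −78 °C to rt; PhMe, 110 °C; then 1 M HCl, THF, rt
Reagents that add atoms: none
Why: LDA enolises the lactone at C1 and O-silylation gives the cyclic silyl ketene acetal, whose array C1=C7–O–C4–C3=C2 undergoes a concerted suprafacial [3,3] shift (Ireland–Claisen rearrangement), the closest known reaction type being the ring contraction of alkenyl lactone silyl ketene acetals to cycloalkenecarboxylic acids. The carbocycle C1–C6 is closed by the sigmatropic C1–C2 bond formation itself, through a bicyclo[2.2.2]-like boat transition state with C1 and C4 as bridgeheads and the C5–C6 tether, the C2=C3 alkene and the O–C7 unit as the three bridges, a chair being excluded because it would require a trans-cyclohexene. C1 is controlled by the C4 carbinol centre, because the alkenyl arm can reach C1 only on the lactone face it occupies, which leaves C7 on the side of the former lactone bridge. C2 is controlled by the E geometry of the C2=C3 alkene, which in the boat turns the prenyl CH2 toward that same bridge and therefore cis to the carboxyl group. The trans lactone allows the reacting half-chair to carry the alkenyl group axial and the phenyl group equatorial and places phenyl cis to the carboxyl group, so the all-cis acid should result. The step needs O-silylation to outrun Claisen self-condensation and C-silylation, which is secured by trapping the enolate with TBSCl/DMPU at −78 °C before warming, and no ketene acetal geometry arises because the C1=C7 bond is endocyclic.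

Step 7
Reactants: 13 (1R,2S,6S)-3-methyl-2-(3-methylbut-2-en-1-yl)-6-phenylcyclohex-3-ene-1-carboxylic acid
Product: 15 (1R,2S,6S)-N-methoxy-N,3-dimethyl-2-(3-methylbut-2-en-1-yl)-6-phenylcyclohex-3-ene-1-carboxamide, via acid chloride 14 (not isolated)
Conditions: 1-chloro-N,N,2-trimethylprop-1-en-1-amine, CH2Cl2, 0 °C; then MeNHOMe·HCl, pyridine, 0 °C to rt
Reagents that add atoms: N,O-dimethylhydroxylamine hydrochloride, CNOC.Cl
Why: The α-chloroenamine forms the acid chloride under neutral conditions that spare the trisubstituted alkenes, and N-acylation then gives the Weinreb amide, any erosion at C1 being harmless because C1 is equilibrated in step 12.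

Step 8
Reactants: 16 3-hydroxy-4,5-dimethoxybenzaldehyde
Product: 17 3,4-dimethoxy-5-(methoxymethoxy)benzaldehyde
Conditions: MOMCl, iPr2NEt, CH2Cl2, 0 °C to rt
Reagents that add atoms: chloromethyl methyl ether, COCCl
Why: O-alkylation of the phenol (Williamson-type acetal formation) protects it before the oxidation and installs the first directing group.

Step 9
Reactants: 17 3,4-dimethoxy-5-(methoxymethoxy)benzaldehyde
Product: 19 3,4-dimethoxy-5-(methoxymethoxy)phenol, via aryl formate 18 (not isolated)
Conditions: mCPBA, CH2Cl2, 0 °C to rt; then K2CO3, MeOH, rt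
Reagents that add atoms: 3-chloroperoxybenzoic acid, OOC(=O)c1cccc(Cl)c1
Why: Baeyer–Villiger oxidation, in which the electron-rich aryl group with a para methoxy substituent migrates in the Criegee intermediate to give the aryl formate, which is methanolysed in the same flask.

Step 10
Reactants: 19 3,4-dimethoxy-5-(methoxymethoxy)phenol
Product: 20 1,2-dimethoxy-3,5-bis(methoxymethoxy)benzene
Conditions: MOMCl, iPr2NEt, CH2Cl2, 0 °C to rt
Reagents that add atoms: chloromethyl methyl ether, COCCl
Why: A second phenol O-alkylation gives the bis-MOM ether, whose two acetal groups flank the carbon to be metalated.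

Step 11
Reactants: 20 1,2-dimethoxy-3,5-bis(methoxymethoxy)benzene; 15 (1R,2S,6S)-N-methoxy-N,3-dimethyl-2-(3-methylbut-2-en-1-yl)-6-phenylcyclohex-3-ene-1-carboxamide
Product: 23 [3,4-dimethoxy-2,6-bis(methoxymethoxy)phenyl][(1R,2S,6S)-3-methyl-2-(3-methylbut-2-en-1-yl)-6-phenylcyclohex-3-en-1-yl]methanone, via aryllithium 21 (not isolated), via lithium hemiaminal adduct 22 (not isolated)
Conditions: 20 (2 equiv), n-BuLi (1.9 equiv), THF, 0 °C; then 15, −78 to 0 °C; AcOH quench
Reagents that add atoms: none
Why: Directed ortho-metalation at the one position flanked by two OMOM groups gives the aryllithium, which adds to the Weinreb amide to form a chelated tetrahedral adduct that resists over-addition and releases the ketone on quench (Weinreb ketone synthesis).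

Step 12
Reactants: 23 [3,4-dimethoxy-2,6-bis(methoxymethoxy)phenyl][(1R,2S,6S)-3-methyl-2-(3-methylbut-2-en-1-yl)-6-phenylcyclohex-3-en-1-yl]methanone
Product: 24 [3,4-dimethoxy-2,6-bis(methoxymethoxy)phenyl][(1S,2S,6S)-3-methyl-2-(3-methylbut-2-en-1-yl)-6-phenylcyclohex-3-en-1-yl]methanone
Conditions: NaOMe (0.3 equiv), MeOH/THF, 60 °C
Reagents that add atoms: none
Why: Reversible enolisation at C1, the only enolisable position, should equilibrate the ketone under thermodynamic control from the crowded all-cis arrangement to the isomer with the aroyl group trans to both neighbours (all three substituents equatorial), which sets C1 as S.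

Step 13
Reactants: 24 [3,4-dimethoxy-2,6-bis(methoxymethoxy)phenyl][(1S,2S,6S)-3-methyl-2-(3-methylbut-2-en-1-yl)-6-phenylcyclohex-3-en-1-yl]methanone
Product: 25 (2,6-dihydroxy-3,4-dimethoxyphenyl)[(1S,2S,6S)-3-methyl-2-(3-methylbut-2-en-1-yl)-6-phenylcyclohex-3-en-1-yl]methanone
Conditions: 3 M aq. HCl, MeOH, 40 °C
Reagents that add atoms: none
Why: Acid-catalysed acetal methanolysis should remove both MOM groups, helped by hydrogen bonding of the freed phenols to the ketone, under conditions mild enough to leave the two trisubstituted alkenes and the stereocentres untouched.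

Compound list
1 | 4-methylpent-3-en-1-ol | CC(C)=CCCO | starting material
2 | 4-methylpent-3-enal | CC(C)=CCC=O | intermediate (not isolated)
3 | (2E)-2,6-dimethylhepta-2,5-dienal | O=C/C(C)=C/CC=C(C)C | intermediate
4 | (4R,5E)-5,9-dimethyldeca-1,5,8-trien-4-yl diisopinocampheylborinate | C=CC[C@@H](OB([C@H]1C[C@H]2C[C@@H]([C@@H]1C)C2(C)C)[C@H]1C[C@H]2C[C@@H]([C@@H]1C)C2(C)C)/C(C)=C/CC=C(C)C | intermediate (not isolated)
5 | (4R,5E)-5,9-dimethyldeca-1,5,8-trien-4-ol | C=CC[C@@H](O)/C(C)=C/CC=C(C)C | intermediate
6 | acryloyl chloride | C=CC(Cl)=O | starting material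
7 | (4R,5E)-5,9-dimethyldeca-1,5,8-trien-4-yl prop-2-enoate | C=CC[C@@H](OC(=O)C=C)/C(C)=C/CC=C(C)C | intermediate
8 | (6R)-6-[(2E)-6-methylhepta-2,5-dien-2-yl]-5,6-dihydro-2H-pyran-2-one | O=C1C=CC[C@@H](O1)/C(C)=C/CC=C(C)C | intermediate
9 | phenylboronic acid | OB(O)c1ccccc1 | starting material
10 | (4S,6R)-6-[(2E)-6-methylhepta-2,5-dien-2-yl]-4-phenyltetrahydro-2H-pyran-2-one (trans; key-step precursor) | O=C1C[C@@H](c2ccccc2)C[C@@H](O1)/C(C)=C/CC=C(C)C | intermediate
11 | tert-butyl({(2R,4S)-2-[(2E)-6-methylhepta-2,5-dien-2-yl]-4-phenyl-3,4-dihydro-2H-pyran-6-yl}oxy)dimethylsilane (TBS ketene acetal of 10) | CC(C)(C)[Si](C)(C)OC1=C[C@@H](c2ccccc2)C[C@@H](O1)/C(C)=C/CC=C(C)C | intermediate (not isolated)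
12 | tert-butyldimethylsilyl (1R,2S,6S)-3-methyl-2-(3-methylbut-2-en-1-yl)-6-phenylcyclohex-3-ene-1-carboxylate | CC(C)(C)[Si](C)(C)OC(=O)[C@@H]1[C@H](CC=C(C)C)C(C)=CC[C@@H]1c1ccccc1 | intermediate (not isolated)
13 | (1R,2S,6S)-3-methyl-2-(3-methylbut-2-en-1-yl)-6-phenylcyclohex-3-ene-1-carboxylic acid (all-cis; key-step product) | OC(=O)[C@@H]1[C@H](CC=C(C)C)C(C)=CC[C@@H]1c1ccccc1 | intermediate
14 | (1R,2S,6S)-3-methyl-2-(3-methylbut-2-en-1-yl)-6-phenylcyclohex-3-ene-1-carbonyl chloride | O=C(Cl)[C@@H]1[C@H](CC=C(C)C)C(C)=CC[C@@H]1c1ccccc1 | intermediate (not isolated)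
15 | (1R,2S,6S)-N-methoxy-N,3-dimethyl-2-(3-methylbut-2-en-1-yl)-6-phenylcyclohex-3-ene-1-carboxamide | CON(C)C(=O)[C@@H]1[C@H](CC=C(C)C)C(C)=CC[C@@H]1c1ccccc1 | intermediate
16 | 3-hydroxy-4,5-dimethoxybenzaldehyde | COc1cc(C=O)cc(O)c1OC | starting material
17 | 3,4-dimethoxy-5-(methoxymethoxy)benzaldehyde | COCOc1cc(C=O)cc(OC)c1OC | intermediate
18 | 3,4-dimethoxy-5-(methoxymethoxy)phenyl formate | COCOc1cc(OC=O)cc(OC)c1OC | intermediate (not isolated)
19 | 3,4-dimethoxy-5-(methoxymethoxy)phenol | COCOc1cc(O)cc(OC)c1OC | intermediate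
20 | 1,2-dimethoxy-3,5-bis(methoxymethoxy)benzene | COCOc1cc(OCOC)c(OC)c(OC)c1 | intermediate
21 | [3,4-dimethoxy-2,6-bis(methoxymethoxy)phenyl]lithium | [Li]c1c(OCOC)cc(OC)c(OC)c1OCOC | intermediate (not isolated)
22 | lithium alkoxide of the N-methoxy-N-methyl hemiaminal formed from 21 and 15 (new carbinol centre undefined) | [Li]OC(N(C)OC)(c1c(OCOC)cc(OC)c(OC)c1OCOC)[C@@H]1[C@H](CC=C(C)C)C(C)=CC[C@@H]1c1ccccc1 | intermediate (not isolated)
23 | [3,4-dimethoxy-2,6-bis(methoxymethoxy)phenyl][(1R,2S,6S)-3-methyl-2-(3-methylbut-2-en-1-yl)-6-phenylcyclohex-3-en-1-yl]methanone (all-cis) | COCOc1cc(OC)c(OC)c(OCOC)c1C(=O)[C@@H]1[C@H](CC=C(C)C)C(C)=CC[C@@H]1c1ccccc1 | intermediate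
24 | [3,4-dimethoxy-2,6-bis(methoxymethoxy)phenyl][(1S,2S,6S)-3-methyl-2-(3-methylbut-2-en-1-yl)-6-phenylcyclohex-3-en-1-yl]methanone (aroyl trans to prenyl and phenyl) | COCOc1cc(OC)c(OC)c(OCOC)c1C(=O)[C@H]1[C@H](CC=C(C)C)C(C)=CC[C@@H]1c1ccccc1 | intermediate
25 | (2,6-dihydroxy-3,4-dimethoxyphenyl)[(1S,2S,6S)-3-methyl-2-(3-methylbut-2-en-1-yl)-6-phenylcyclohex-3-en-1-yl]methanone | COc1cc(O)c(C(=O)[C@H]2[C@H](CC=C(C)C)C(C)=CC[C@@H]2c2ccccc2)c(O)c1OC | target

Total step count: 13. Longest linear sequence: 10 steps (steps 1–7 and 11–13); steps 8–10 form the three-step aryl branch.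

Steps most likely to fail

Step 6, the ring contraction. O-silylation of the lactone enolate may lose out to Claisen self-condensation or C-silylation. The boat-constrained shift, which must bring a trisubstituted alkene under the ring, may also be slow enough for the ketene acetal to decompose by loss of the allylic carboxylate. The fallback gives up the lactone and builds the ring by cycloaddition, setting out from 20. Lithiation as in step 11 and acylation of 21 with (E)-N-methoxy-N-methylcinnamamide would give (E)-1-[3,4-dimethoxy-2,6-bis(methoxymethoxy)phenyl]-3-phenylprop-2-en-1-one F1. Acidic methanolysis would free (E)-1-(2,6-dihydroxy-3,4-dimethoxyphenyl)-3-phenylprop-2-en-1-one F2. An enantioselective Diels–Alder reaction of this 2'-hydroxychalcone with (E)-β-ocimene, mediated by a chiral BINOL–borate complex, would then form ring C1–C6 with the aroyl and phenyl groups trans. After separation from regio- and endo/exo isomers this comes back to the route at 25.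

Step 11, the aryllithium addition. At the crowded amide carbonyl, deprotonation at C1 or base-induced cleavage of the N–OMe group may outrun carbonyl addition, and metalation of 20 may partly occur at the position between OMOM and OMe. The fallback uses the far more electrophilic aldehyde and sets out from 13. LiAlH4 reduction would give [(1R,2S,6S)-3-methyl-2-(3-methylbut-2-en-1-yl)-6-phenylcyclohex-3-en-1-yl]methanol F3. Dess–Martin oxidation would give (1R,2S,6S)-3-methyl-2-(3-methylbut-2-en-1-yl)-6-phenylcyclohex-3-ene-1-carbaldehyde F4. Addition of 21 at −78 °C would give the secondary carbinol [3,4-dimethoxy-2,6-bis(methoxymethoxy)phenyl][(1R,2S,6S)-3-methyl-2-(3-methylbut-2-en-1-yl)-6-phenylcyclohex-3-en-1-yl]methanol F5 as a mixture at the new centre. A second Dess–Martin oxidation comes back to the route at 23.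

Step 4, the ring-closing metathesis. The ruthenium alkylidene formed at the allyl terminus may close onto the prenyl-type alkene with loss of isobutene, or oligomerise, instead of closing onto the electron-poor acrylate. The fallback avoids metathesis and sets out from 3, bypassing steps 2 and 3 as well. An enantioselective hetero-Diels–Alder reaction of 3 with (E)-1-methoxybuta-1,3-diene under a chiral tridentate Schiff-base chromium(III) catalyst, with the catalyst antipode chosen for the 6R centre, would give (6R)-2-methoxy-6-[(2E)-6-methylhepta-2,5-dien-2-yl]-5,6-dihydro-2H-pyran F6. Mild acid hydrolysis (PPTS, wet acetone) would give the lactol (6R)-6-[(2E)-6-methylhepta-2,5-dien-2-yl]-5,6-dihydro-2H-pyran-2-ol F7. Oxidation with MnO2 comes back to the route at 8.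

Further compounds
F1 | step 6 | (E)-1-[3,4-dimethoxy-2,6-bis(methoxymethoxy)phenyl]-3-phenylprop-2-en-1-one | COCOc1cc(OC)c(OC)c(OCOC)c1C(=O)/C=C/c1ccccc1
F2 | step 6 | (E)-1-(2,6-dihydroxy-3,4-dimethoxyphenyl)-3-phenylprop-2-en-1-one | COc1cc(O)c(C(=O)/C=C/c2ccccc2)c(O)c1OC
F3 | step 11 | [(1R,2S,6S)-3-methyl-2-(3-methylbut-2-en-1-yl)-6-phenylcyclohex-3-en-1-yl]methanol | OC[C@@H]1[C@H](CC=C(C)C)C(C)=CC[C@@H]1c1ccccc1
F4 | step 11 | (1R,2S,6S)-3-methyl-2-(3-methylbut-2-en-1-yl)-6-phenylcyclohex-3-ene-1-carbaldehyde | O=C[C@@H]1[C@H](CC=C(C)C)C(C)=CC[C@@H]1c1ccccc1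
F5 | step 11 | [3,4-dimethoxy-2,6-bis(methoxymethoxy)phenyl][(1R,2S,6S)-3-methyl-2-(3-methylbut-2-en-1-yl)-6-phenylcyclohex-3-en-1-yl]methanol (carbinol centre undefined) | COCOc1cc(OC)c(OC)c(OCOC)c1C(O)[C@@H]1[C@H](CC=C(C)C)C(C)=CC[C@@H]1c1ccccc1
F6 | step 4 | (6R)-2-methoxy-6-[(2E)-6-methylhepta-2,5-dien-2-yl]-5,6-dihydro-2H-pyran (acetal centre undefined) | COC1C=CC[C@@H](O1)/C(C)=C/CC=C(C)C
F7 | step 4 | (6R)-6-[(2E)-6-methylhepta-2,5-dien-2-yl]-5,6-dihydro-2H-pyran-2-ol (lactol centre undefined) | OC1C=CC[C@@H](O1)/C(C)=C/CC=C(C)C
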